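The earlier runs and the new flask are calculated on assumed constants.

In ochre, carrying the first rate of G's loss through to the last reading promises too much conversion.

| setting | ochre | green | autumn | dusk | winter |
|---|---|---|---|---|---|
| G | 0.071 M | 0.071 M | 0.071 M | 0.071 M | 0.071 M |
| E | 3.6 equiv | 11 equiv | 3.00 equiv | 4.50 equiv | 6.80 equiv |
| remark | run made earlier | run made earlier |  |  |  |
| time |  |  | 5.0 d | 5.0 d | 5.0 d |

| run | time / d | G / % | J / % |
|---|---|---|---|
| ochre | 0.417 | 75.0 | 25.6 |
| ochre | 0.833 | 60.2 | 39.0 |
| ochre | 1.25 | 49.0 | 48.2 |
| ochre | 2.50 | 29.6 | 58.0 |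
| ochre | 5.00 | 11.9 | 54.9 |
| green | 0.417 | 40.9 | 59.2 |
| green | 1.25 | 10.8 | 86.7 |
| green | 2.50 | 1.6 | 88.5 |
| green | 4.00 | 0.2 | 82.4 |
| green | 5.00 | 0.4 | 77.9 |

(each reading ± 0.3 percentage points)

1. part of the G that has reacted at the end, autumn
2. part of the G that has reacted at the end, dusk
3. part of the G that has reacted at the end, winter
4. what raising the equivalents of E from its lowest to its highest value here does to the part of the G that has reacted (changes below 5 percentage points count as none) (it falls / it rises / no change)

- the analysis behind the earlier runs scatters by 0.3 percentage points, standard deviation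

Does the rate follow E? The first readings give a decay constant of 0.690 d⁻¹ in ochre and 2.14 d⁻¹ in green, a ratio of 3.10 against 3.06 in equivalents. So G starts out pseudo-first-order, with a constant in step with the E charged.

Does that constant last? In ochre it foretells 3.17 % of G left at 5.00 d, but 11.9 % was read, so the run slows. Ochre ran as long as the new flasks, so its last reading already contains that slowing. In ochre, the ln of the charged c_G over the final c_G, divided by the equivalents, reads 0.591; call this the reach per equivalent over that time.

Does the reach hold at another charge? At 2.50 d the same count gives 0.338 for ochre and 0.376 for green, a rise of 11.2 % for 3.06 times the E. So the reach from ochre serves as an estimate, though these two readings put it a little low for green. Multiplied by the equivalents, it gives a reckoning of 83.0 % reacted in autumn, 93.0 % in dusk and 98.2 % in winter, a rise of 15 percentage points.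

The forecast, noting that “the rate is first order in E” and interpolating between the two runs, gives 82 %, 94 % and 98.9 %, and says it rises. In winter it stands 0.69 points above this reckoning.

The flasks give 82.3 %, 93.9 % and 99.0 %: it rises, by 17 points.

    G + E → X + J (k = 0.135 M⁻¹ h⁻¹)
    E + X ⇌ L, settled at all times (K = 133 M⁻¹)
    X + J → Q (k = 2.54 M⁻¹ h⁻¹)
    E ⇌ D (K = 0.379, k = 0.0243 h⁻¹)

The reach counts the E charged, and free E at the end stands at 41.5 % of its own charge in autumn and 54.8 % in winter. Winter's own reach comes to 0.674 against the 0.591 carried from ochre. Put to the neighbour of winter with 4.10 equiv of E, the carried reach leaves 8.86 % of G, and at 5.00 d that flask holds 8.2 % of its charged G.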